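The constants are read here as times at the charged amounts; the scheme and the flasks are these.

    starting material + target → side product (k1 = 210 /M/s, Ea1 = 39.0 kJ/mol)
    starting material + reagent → isomer of the product (k2 = 220 /M/s, Ea2 = 38.0 kJ/mol)
    solid substrate ⇌ starting material, rate k3*(cs3 - [starting material]) while solid is left; crystals form when [starting material] > cs3 (cs3 = 0.54 mM, k3 = 0.24 /s)
    starting material + reagent → second isomer (k4 = 180 /M/s, Ea4 = 38.0 kJ/mol)
    starting material + reagent → target (k5 = 110 /M/s, Ea5 = 38.0 kJ/mol)
    (constants at 5 °C)

common to all: solid substrate 2.0 mM; reagent 2.00 mM; time 20 s

| charge | temperature |
|---|---|
| eta | 65 °C |
| epsilon | 35 °C |
| gamma | 5 °C |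

- a species is counted by the solid substrate in it: one side product counts as two
- given per volume of solution although it is solid: solid substrate
- all constants are for 5 °C and move with temperature by the activation energies
- at the start none of the solid substrate is in solution
- what has only dissolved of solid substrate counts as not reacted

- the flask with the highest share of target in all that became target or isomer of the product or second isomer or side product ("all alike" if they lie within 1.5 percentage points) (eta / epsilon / gamma / all alike)
- share of target in all that became target or isomer of the product or second isomer or side product, eta
- share of target in all that became target or isomer of the product or second isomer or side product, epsilon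
- share of target in all that became target or isomer of the product or second isomer or side product, gamma

Dissolving runs at 0.130 mM/s at its fastest, so the charge needs at least 15.4 s, which is less than the 20 s allowed. At its charged amount, reagent gives dissolved starting material a lifetime of 0.980 s at 5 °C, so gamma starts by keeping up with the solid. But that time stretches as reagent falls.

Steps 2, 4 and 5 differ in activation energy by 0 kJ/mol, so target is 21.6% of what reagent turns over. Step 1 differs by 1.00 kJ/mol, which this reckoning neglects.

Target is also consumed by starting material, but [starting material] stands as a factor in both its making and its loss. It therefore cancels when target is reckoned against reagent used instead of time. With b the part of reagent left, f that split and a = k1/(k2+k4+k5) = 0.412, target as a part of the charge is f/(1−a)·(b^a−b), a factor of 0.367 on the bracket.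

This curve peaks at b = a^(1/(1−a)), the crest reagent, which is 22.1% of the charge. The crest target is 11.6%.

A finished flask holds as many side product molecules as reagent left, and trial on the curve gives 8.94% reagent left and a share of 10.3%. Eta, with that lifetime shorter by a factor of 18, is reckoned finished, and epsilon is taken as finished too.

In gamma, the lifetime of starting material at crest reagent is 4.43 s, close to the 4.60 s that remain after the shortest possible feed, so gamma is not reckoned finished. Taken to stop at the crest, which is a rough guess, gamma is reckoned at a share of 14.0%.

The forecast gives 10%, 10.4% and 14.4% and names gamma, holding that in gamma “less of that late over-reaction has happened”.

The flasks give 9.96% for eta, 10.3% for epsilon and 14.0% for gamma, so gamma stands highest. Gamma ends at a conversion of 82.8% with 22% of its reagent left, beside the crest reagent of 22.1%. The curve falls to nothing as b does, and the neighbour of eta charged with 1.2 mM of reagent keeps 0% of it and ends with a target share of 0%.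

(The rate constants are assumed; the rest is arithmetic.)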